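**Retrosynthetic overview**
- Target 29 ← neutral sulfoxide elimination ← BCl3 debenzylation ← masked α-methylenation ← C7 Friedel–Crafts acylation ← ketone 21 ← reductive Nef reaction of nitronate 20.
- 20 ← aryne annulation of silyl triflate 6 with hydroxy nitroalkene 17: O1–C7a and C3a–C3 form in one operation and close the dihydrofuran, the only ring made in the route.
- Feature used: O1 and C3 sit on the adjacent ring A carbons C7a and C3a, the C4 oxygen lies beside C3a and a second oxygen sits at C6. Ring A is therefore a 3,5-dioxygenated benzyne polarised by the oxygen next to its triple bond, and the C3 aroyl carbonyl is carried as a nitroalkene.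
- 17 ← Henry reaction/dehydration of aldehyde 13 (C2 from (S)-4-hydroxymandelic acid) with arylnitromethane 9; 6 ← 3,5-bis(benzyloxy)phenol by bromination, silylation, retro-Brook shift and triflation.
- Ring order: five benzene rings bought, dihydrofuran closed in step 11; C7 side chain and the exocyclic methylene added last.

Key step: step 11

Remark: all six phenols are carried as benzyl ethers, because the BBr3-type conditions needed for aryl methyl ethers are expected to open the C2–O1 bond of a 2-aryl-2,3-dihydrobenzofuran with a C3 carbonyl group; compounds 1, 7, 10 and 22 are assumed to be purchasable.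

Step 1
Reactants: 1 3,5-bis(benzyloxy)phenol
Product: 2 3,5-bis(benzyloxy)-2-bromophenol
Conditions: NBS (1.0 equiv), CH2Cl2, −78 → 23 °C
Reagents that add atoms: N-bromosuccinimide, O=C1CCC(=O)N1Br
Why: Electrophilic aromatic bromination is expected at C2, ortho to the free hydroxyl and para to a benzyloxy group, because C4 is shielded by two benzyloxy groups; the minor 4-bromo isomer would be removed by chromatography.

Step 2
Reactants: 2 3,5-bis(benzyloxy)-2-bromophenol
Product: 3 [3,5-bis(benzyloxy)-2-bromophenoxy]trimethylsilane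
Conditions: HMDS, THF, 65 °C
Reagents that add atoms: hexamethyldisilazane, C[Si](C)(C)N[Si](C)(C)C
Why: O-Silylation of the phenol with HMDS should give the aryl silyl ether needed for the silyl shift, with ammonia as the only by-product.

Step 3
Reactants: 3 [3,5-bis(benzyloxy)-2-bromophenoxy]trimethylsilane
Product: 6 3,5-bis(benzyloxy)-2-(trimethylsilyl)phenyl trifluoromethanesulfonate, via aryllithium 4 (not isolated), via lithium silylphenoxide 5 (not isolated)
Conditions: n-BuLi, THF, −78 °C; then Tf2O, −78 → 0 °C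
Reagents that add atoms: trifluoromethanesulfonic anhydride, O=S(=O)(OS(=O)(=O)C(F)(F)F)C(F)(F)F
Why: Bromine–lithium exchange gives 4, its 1,3 O-to-C silyl shift (retro-Brook rearrangement) gives 5, and O-triflation then delivers the ortho-silyl aryl triflate that serves as fluoride-triggered aryne precursor.

Step 4
Reactants: 7 4-bromoresorcinol
Product: 8 2,4-bis(benzyloxy)-1-bromobenzene
Conditions: BnBr, K2CO3, DMF, 23 → 60 °C
Reagents that add atoms: benzyl bromide, BrCc1ccccc1
Why: Williamson ether synthesis on both phenoxide oxygens.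

Step 5
Reactants: 8 2,4-bis(benzyloxy)-1-bromobenzene
Product: 9 2,4-bis(benzyloxy)-1-(nitromethyl)benzene
Conditions: Pd2(dba)3 (cat.), XPhos (cat.), Cs2CO3, CH3NO2/1,4-dioxane, 4 Å sieves, 50 °C
Reagents that add atoms: nitromethane, C[N+](=O)[O-]
Why: Palladium-catalysed cross-coupling of the aryl bromide with the nitronate of nitromethane (C-arylation of nitromethane), a reaction suited to electron-rich bromides with a bulky biaryl phosphine.

Step 6
Reactants: 10 (S)-4-hydroxymandelic acid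
Product: 11 benzyl (S)-2-[4-(benzyloxy)phenyl]-2-hydroxyacetate
Conditions: BnBr (2.1 equiv), K2CO3, DMF, 0 → 23 °C
Reagents that add atoms: benzyl bromide, BrCc1ccccc1
Why: Carbonate-mediated O-benzylation of the carboxylate and the phenoxide (Williamson type) leaves the less acidic secondary alcohol free and does not touch the stereocentre.

Step 7
Reactants: 11 benzyl (S)-2-[4-(benzyloxy)phenyl]-2-hydroxyacetate
Product: 12 benzyl (S)-2-[4-(benzyloxy)phenyl]-2-[(tert-butyldimethylsilyl)oxy]acetate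
Conditions: TBSCl, imidazole, DMF, 23 °C
Reagents that add atoms: tert-butyldimethylsilyl chloride, CC(C)(C)[Si](C)(C)Cl
Why: Silylation of the secondary alcohol masks it for the reduction and condensation steps.

Step 8
Reactants: 12 benzyl (S)-2-[4-(benzyloxy)phenyl]-2-[(tert-butyldimethylsilyl)oxy]acetate
Product: 13 (S)-2-[4-(benzyloxy)phenyl]-2-[(tert-butyldimethylsilyl)oxy]acetaldehyde
Conditions: i-Bu2AlH (1.1 equiv), CH2Cl2, −78 °C; then MeOH, aq. potassium sodium tartrate
Reagents that add atoms: none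
Why: Low-temperature hydride reduction of the ester with one equivalent of i-Bu2AlH stops at the aldehyde oxidation level, and the α-silyloxy aldehyde is used at once without chromatography to keep its α-centre intact.

Step 9
Reactants: 13 (S)-2-[4-(benzyloxy)phenyl]-2-[(tert-butyldimethylsilyl)oxy]acetaldehyde; 9 2,4-bis(benzyloxy)-1-(nitromethyl)benzene
Product: 16 tert-butyl{[(1R,2E)-3-[2,4-bis(benzyloxy)phenyl]-1-[4-(benzyloxy)phenyl]-3-nitroprop-2-en-1-yl]oxy}dimethylsilane, via nitroaldol 14 (not isolated), via nitroaldol mesylate 15 (not isolated)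
Conditions: Et3N (0.2 equiv), THF, 0 °C; then MsCl, Et3N, −20 → 0 °C
Reagents that add atoms: none
Why: Henry reaction of the acidic arylnitromethane with 13 under catalytic amine, then mesylation and E1cB elimination through the nitronate, should give the conjugated nitroalkene; the carbinol centre comes from 10 and is not a reacting centre, the two new centres of 14 are removed again, and either alkene geometry would serve in step 11.

Step 10
Reactants: 16 tert-butyl{[(1R,2E)-3-[2,4-bis(benzyloxy)phenyl]-1-[4-(benzyloxy)phenyl]-3-nitroprop-2-en-1-yl]oxy}dimethylsilane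
Product: 17 (1R,2E)-3-[2,4-bis(benzyloxy)phenyl]-1-[4-(benzyloxy)phenyl]-3-nitroprop-2-en-1-ol
Conditions: HF·pyridine, THF/pyridine, 0 → 23 °C
Reagents that add atoms: none
Why: Acidic fluoride cleaves the Si–O bond without the basic conditions that would deprotonate the γ-position of the nitroalkene.

Step 11
Reactants: 17 (1R,2E)-3-[2,4-bis(benzyloxy)phenyl]-1-[4-(benzyloxy)phenyl]-3-nitroprop-2-en-1-ol; 6 3,5-bis(benzyloxy)-2-(trimethylsilyl)phenyl trifluoromethanesulfonate
Product: 20 cesium nitronate of (2R,3S)-trans-4,6-bis(benzyloxy)-3-{[2,4-bis(benzyloxy)phenyl]nitromethyl}-2-[4-(benzyloxy)phenyl]-2,3-dihydro-1-benzofuran, via aryne 18 (not isolated), via aryl anion 19 (not isolated)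
Conditions: CsF (4 equiv), 18-crown-6, THF, 23 °C, 6 (1.3 equiv) added over 4 h; then concentrated and used crude
Reagents that add atoms: cesium fluoride, [Cs+].[F-]
Why: Proposed new method: fluoride removes the silyl group of 6 with loss of triflate to give aryne 18; the fluoride-activated hydroxyl of 17 adds to the aryne carbon distal to the flanking benzyloxy group (future C7a), which leaves the carbanion of 19 on the carbon next to that inductively withdrawing oxygen (future C3a), and this carbanion adds to the β-carbon of the tethered nitroalkene to give nitronate 20. The closest known reaction type is the fluoride-induced aryne annulation in which a phenol, amide or carbamate adds and the aryl anion is trapped by a tethered ester, ketone or enone; a secondary alkoxide with a nitroalkene acceptor is the extension proposed here. The dihydrofuran closes by a 5-exo-trig conjugate addition of C3a onto C3, the C=C bond being exocyclic to the new ring. C2 comes unchanged from 17, and C3 is set by it through allylic 1,3-strain: with C2–H eclipsing the nitroalkene, the carbanion is delivered from the face of the tethering oxygen and the nitronate carbon ends anti to the C2 aryl group (trans), the arrangement to which C3 can also return once it is α to the ketone. The step needs regioselective O-attack, secured by the benzyloxy group beside the triple bond, and ring closure faster than protonation of 19, for which the aprotic medium, the high electrophilicity of the nitroalkene and the slow release of the aryne are relied on.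

Step 12
Reactants: 20 cesium nitronate of (2R,3S)-trans-4,6-bis(benzyloxy)-3-{[2,4-bis(benzyloxy)phenyl]nitromethyl}-2-[4-(benzyloxy)phenyl]-2,3-dihydro-1-benzofuran
Product: 21 {(2R,3R)-4,6-bis(benzyloxy)-2-[4-(benzyloxy)phenyl]-2,3-dihydro-1-benzofuran-3-yl}[2,4-bis(benzyloxy)phenyl]methanone
Conditions: TiCl3 (aq., 5 equiv), NH4OAc buffer (pH 5–6), THF/MeOH/H2O, 0 → 23 °C
Reagents that add atoms: water, O
Why: Reductive Nef reaction: trivalent titanium reduces the nitronate at nitrogen and the resulting C=N bond is hydrolysed in the buffered medium to the aryl ketone; C3, now α to the ketone, stays trans, which is also the thermodynamically preferred arrangement.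

Step 13
Reactants: 21 {(2R,3R)-4,6-bis(benzyloxy)-2-[4-(benzyloxy)phenyl]-2,3-dihydro-1-benzofuran-3-yl}[2,4-bis(benzyloxy)phenyl]methanone; 22 [4-(benzyloxy)phenyl]acetic acid
Product: 24 1-{(2R,3R)-4,6-bis(benzyloxy)-3-[2,4-bis(benzyloxy)benzoyl]-2-[4-(benzyloxy)phenyl]-2,3-dihydro-1-benzofuran-7-yl}-2-[4-(benzyloxy)phenyl]ethan-1-one, via mixed anhydride 23 (not isolated)
Conditions: TFAA (3 equiv), CH2Cl2, 0 → 23 °C
Reagents that add atoms: none
Why: Friedel–Crafts acylation by mixed anhydride 23: ring A is the only ring with three oxygen donors, and C7, flanked by the tied-back ring oxygen and one benzyloxy group, is less hindered than C5 between two benzyloxy groups; the mild Brønsted medium should spare the benzyl ethers and the C2–O1 bond.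

Step 14
Reactants: 24 1-{(2R,3R)-4,6-bis(benzyloxy)-3-[2,4-bis(benzyloxy)benzoyl]-2-[4-(benzyloxy)phenyl]-2,3-dihydro-1-benzofuran-7-yl}-2-[4-(benzyloxy)phenyl]ethan-1-one
Product: 26 1-{(2R,3R)-4,6-bis(benzyloxy)-3-[2,4-bis(benzyloxy)benzoyl]-2-[4-(benzyloxy)phenyl]-2,3-dihydro-1-benzofuran-7-yl}-2-[4-(benzyloxy)phenyl]-3-(phenylsulfanyl)propan-1-one (both epimers at the new centre), via enone 25 (not isolated)
Conditions: (CH2O)n, i-Pr2NH·CF3CO2H, CF3CO2H (cat.), THF, 65 °C; then PhSH, Et3N, 23 °C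
Reagents that add atoms: paraformaldehyde (formaldehyde), C=O; thiophenol, Sc1ccccc1
Why: Mannich-type α-methylenation occurs at the only ketone CH2 group (the tertiary C3–H cannot give an alkene), and thia-Michael addition of thiophenol masks the reactive 2-arylpropenone as a β-sulfanyl ketone for the Lewis acid step; the new centre α to the C7 ketone is uncontrolled and is removed in step 16.

Step 15
Reactants: 26 1-{(2R,3R)-4,6-bis(benzyloxy)-3-[2,4-bis(benzyloxy)benzoyl]-2-[4-(benzyloxy)phenyl]-2,3-dihydro-1-benzofuran-7-yl}-2-[4-(benzyloxy)phenyl]-3-(phenylsulfanyl)propan-1-one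
Product: 27 1-[(2R,3R)-3-(2,4-dihydroxybenzoyl)-4,6-dihydroxy-2-(4-hydroxyphenyl)-2,3-dihydro-1-benzofuran-7-yl]-2-(4-hydroxyphenyl)-3-(phenylsulfanyl)propan-1-one
Conditions: BCl3 (excess), C6HMe5, CH2Cl2, −78 °C; then H2O
Reagents that add atoms: none
Why: BCl3 cleaves aryl benzyl ethers at −78 °C with pentamethylbenzene as a non-basic scavenger of the benzyl cation (Friedel–Crafts benzylation of the scavenger), conditions chosen because they should leave the C2–O1 bond, the ketones and the thioether intact.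

Step 16
Reactants: 27 1-[(2R,3R)-3-(2,4-dihydroxybenzoyl)-4,6-dihydroxy-2-(4-hydroxyphenyl)-2,3-dihydro-1-benzofuran-7-yl]-2-(4-hydroxyphenyl)-3-(phenylsulfanyl)propan-1-one
Product: 29 1-[(2R,3R)-3-(2,4-dihydroxybenzoyl)-4,6-dihydroxy-2-(4-hydroxyphenyl)-2,3-dihydro-1-benzofuran-7-yl]-2-(4-hydroxyphenyl)prop-2-en-1-one, via sulfoxide 28 (not isolated)
Conditions: mCPBA (1.0 equiv), THF, −78 → −40 °C; then 40 °C; pH 5 work-up
Reagents that add atoms: none
Why: Chemoselective S-oxidation at low temperature followed by thermal syn-elimination of the sulfoxide (its α-hydrogen is benzylic and α to the ketone) should release the 2-arylpropenone under neutral conditions, so that no phenoxide forms that could add to the new enone.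

**Compound list**
1 | 3,5-bis(benzyloxy)phenol | Oc1cc(OCc2ccccc2)cc(OCc2ccccc2)c1 | starting material
2 | 3,5-bis(benzyloxy)-2-bromophenol | Oc1cc(OCc2ccccc2)cc(OCc2ccccc2)c1Br | intermediate
3 | [3,5-bis(benzyloxy)-2-bromophenoxy]trimethylsilane | C[Si](C)(C)Oc1cc(OCc2ccccc2)cc(OCc2ccccc2)c1Br | intermediate
4 | {2,4-bis(benzyloxy)-6-[(trimethylsilyl)oxy]phenyl}lithium | C[Si](C)(C)Oc1cc(OCc2ccccc2)cc(OCc2ccccc2)c1[Li] | intermediate
5 | lithium 3,5-bis(benzyloxy)-2-(trimethylsilyl)phenoxide | [Li+].[O-]c1cc(OCc2ccccc2)cc(OCc2ccccc2)c1[Si](C)(C)C | intermediate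
6 | 3,5-bis(benzyloxy)-2-(trimethylsilyl)phenyl trifluoromethanesulfonate | C[Si](C)(C)c1c(OCc2ccccc2)cc(OCc2ccccc2)cc1OS(=O)(=O)C(F)(F)F | intermediate
7 | 4-bromoresorcinol (4-bromobenzene-1,3-diol) | Oc1ccc(Br)c(O)c1 | starting material
8 | 2,4-bis(benzyloxy)-1-bromobenzene | Brc1ccc(OCc2ccccc2)cc1OCc1ccccc1 | intermediate
9 | 2,4-bis(benzyloxy)-1-(nitromethyl)benzene | [O-][N+](=O)Cc1ccc(OCc2ccccc2)cc1OCc1ccccc1 | intermediate
10 | (S)-4-hydroxymandelic acid | O[C@@H](c1ccc(O)cc1)C(=O)O | starting material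
11 | benzyl (S)-2-[4-(benzyloxy)phenyl]-2-hydroxyacetate | O[C@@H](c1ccc(OCc2ccccc2)cc1)C(=O)OCc1ccccc1 | intermediate
12 | benzyl (S)-2-[4-(benzyloxy)phenyl]-2-[(tert-butyldimethylsilyl)oxy]acetate | CC(C)(C)[Si](C)(C)O[C@@H](c1ccc(OCc2ccccc2)cc1)C(=O)OCc1ccccc1 | intermediate
13 | (S)-2-[4-(benzyloxy)phenyl]-2-[(tert-butyldimethylsilyl)oxy]acetaldehyde | CC(C)(C)[Si](C)(C)O[C@@H](c1ccc(OCc2ccccc2)cc1)C=O | intermediate
14 | (3S)-1-[2,4-bis(benzyloxy)phenyl]-3-[4-(benzyloxy)phenyl]-3-[(tert-butyldimethylsilyl)oxy]-1-nitropropan-2-ol (diastereomers at C1 and C2) | CC(C)(C)[Si](C)(C)O[C@@H](c1ccc(OCc2ccccc2)cc1)C(O)C([N+](=O)[O-])c1ccc(OCc2ccccc2)cc1OCc1ccccc1 | intermediate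
15 | (3S)-1-[2,4-bis(benzyloxy)phenyl]-3-[4-(benzyloxy)phenyl]-3-[(tert-butyldimethylsilyl)oxy]-1-nitropropan-2-yl methanesulfonate (diastereomers) | CC(C)(C)[Si](C)(C)O[C@@H](c1ccc(OCc2ccccc2)cc1)C(OS(C)(=O)=O)C([N+](=O)[O-])c1ccc(OCc2ccccc2)cc1OCc1ccccc1 | intermediate
16 | tert-butyl{[(1R,2E)-3-[2,4-bis(benzyloxy)phenyl]-1-[4-(benzyloxy)phenyl]-3-nitroprop-2-en-1-yl]oxy}dimethylsilane | CC(C)(C)[Si](C)(C)O[C@@H](c1ccc(OCc2ccccc2)cc1)/C=C(/[N+](=O)[O-])c1ccc(OCc2ccccc2)cc1OCc1ccccc1 | intermediate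
17 | (1R,2E)-3-[2,4-bis(benzyloxy)phenyl]-1-[4-(benzyloxy)phenyl]-3-nitroprop-2-en-1-ol | O[C@@H](c1ccc(OCc2ccccc2)cc1)/C=C(/[N+](=O)[O-])c1ccc(OCc2ccccc2)cc1OCc1ccccc1 | intermediate
18 | 3,5-bis(benzyloxy)benzyne | C1#CC(OCc2ccccc2)=CC(OCc2ccccc2)=C1 | intermediate
19 | cesium 2,4-bis(benzyloxy)-6-{[(1R,2E)-3-[2,4-bis(benzyloxy)phenyl]-1-[4-(benzyloxy)phenyl]-3-nitroprop-2-en-1-yl]oxy}benzenide | [Cs+].[c-]1c(OCc2ccccc2)cc(OCc2ccccc2)cc1O[C@@H](c1ccc(OCc2ccccc2)cc1)/C=C(/[N+](=O)[O-])c1ccc(OCc2ccccc2)cc1OCc1ccccc1 | intermediate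
20 | cesium nitronate of (2R,3S)-trans-4,6-bis(benzyloxy)-3-{[2,4-bis(benzyloxy)phenyl]nitromethyl}-2-[4-(benzyloxy)phenyl]-2,3-dihydro-1-benzofuran | c1ccccc1COc1cc(OCc3ccccc3)c2c(c1)O[C@@H](c1ccc(OCc3ccccc3)cc1)[C@@H]2C(=[N+]([O-])[O-])c1ccc(OCc3ccccc3)cc1OCc1ccccc1.[Cs+] | intermediate
21 | {(2R,3R)-4,6-bis(benzyloxy)-2-[4-(benzyloxy)phenyl]-2,3-dihydro-1-benzofuran-3-yl}[2,4-bis(benzyloxy)phenyl]methanone (trans) | c1ccccc1COc1cc(OCc3ccccc3)c2c(c1)O[C@@H](c1ccc(OCc3ccccc3)cc1)[C@@H]2C(=O)c1ccc(OCc3ccccc3)cc1OCc1ccccc1 | intermediate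
22 | [4-(benzyloxy)phenyl]acetic acid | OC(=O)Cc1ccc(OCc2ccccc2)cc1 | starting material
23 | [4-(benzyloxy)phenyl]acetic trifluoroacetic anhydride | O=C(Cc1ccc(OCc2ccccc2)cc1)OC(=O)C(F)(F)F | intermediate
24 | 1-{(2R,3R)-4,6-bis(benzyloxy)-3-[2,4-bis(benzyloxy)benzoyl]-2-[4-(benzyloxy)phenyl]-2,3-dihydro-1-benzofuran-7-yl}-2-[4-(benzyloxy)phenyl]ethan-1-one | O=C(Cc1ccc(OCc2ccccc2)cc1)c1c(OCc2ccccc2)cc(OCc2ccccc2)c2c1O[C@@H](c1ccc(OCc3ccccc3)cc1)[C@@H]2C(=O)c1ccc(OCc3ccccc3)cc1OCc1ccccc1 | intermediate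
25 | 1-{(2R,3R)-4,6-bis(benzyloxy)-3-[2,4-bis(benzyloxy)benzoyl]-2-[4-(benzyloxy)phenyl]-2,3-dihydro-1-benzofuran-7-yl}-2-[4-(benzyloxy)phenyl]prop-2-en-1-one | C=C(c1ccc(OCc2ccccc2)cc1)C(=O)c1c(OCc2ccccc2)cc(OCc2ccccc2)c2c1O[C@@H](c1ccc(OCc3ccccc3)cc1)[C@@H]2C(=O)c1ccc(OCc3ccccc3)cc1OCc1ccccc1 | intermediate
26 | 1-{(2R,3R)-4,6-bis(benzyloxy)-3-[2,4-bis(benzyloxy)benzoyl]-2-[4-(benzyloxy)phenyl]-2,3-dihydro-1-benzofuran-7-yl}-2-[4-(benzyloxy)phenyl]-3-(phenylsulfanyl)propan-1-one (epimers at C2 of the propanone) | O=C(C(CSc1ccccc1)c1ccc(OCc2ccccc2)cc1)c1c(OCc2ccccc2)cc(OCc2ccccc2)c2c1O[C@@H](c1ccc(OCc3ccccc3)cc1)[C@@H]2C(=O)c1ccc(OCc3ccccc3)cc1OCc1ccccc1 | intermediate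
27 | 1-[(2R,3R)-3-(2,4-dihydroxybenzoyl)-4,6-dihydroxy-2-(4-hydroxyphenyl)-2,3-dihydro-1-benzofuran-7-yl]-2-(4-hydroxyphenyl)-3-(phenylsulfanyl)propan-1-one (epimers at C2 of the propanone) | O=C(C(CSc1ccccc1)c1ccc(O)cc1)c1c(O)cc(O)c2c1O[C@@H](c1ccc(O)cc1)[C@@H]2C(=O)c1ccc(O)cc1O | intermediate
28 | 1-[(2R,3R)-3-(2,4-dihydroxybenzoyl)-4,6-dihydroxy-2-(4-hydroxyphenyl)-2,3-dihydro-1-benzofuran-7-yl]-2-(4-hydroxyphenyl)-3-(phenylsulfinyl)propan-1-one (mixture of diastereomers) | O=C(C(CS(=O)c1ccccc1)c1ccc(O)cc1)c1c(O)cc(O)c2c1O[C@@H](c1ccc(O)cc1)[C@@H]2C(=O)c1ccc(O)cc1O | intermediate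
29 | 1-[(2R,3R)-3-(2,4-dihydroxybenzoyl)-4,6-dihydroxy-2-(4-hydroxyphenyl)-2,3-dihydro-1-benzofuran-7-yl]-2-(4-hydroxyphenyl)prop-2-en-1-one (CNP0162111.1) | C=C(C(=O)c1c(O)cc(O)c2c1O[C@@H](c1ccc(O)cc1)[C@@H]2C(=O)c1ccc(O)cc1O)c1ccc(O)cc1 | target

**Totals**
Total step count: 16. Longest linear sequence: 11 steps (steps 6–16, from 10).

**Steps most likely to fail**

1. Step 11 (proposed new method). What may go wrong: protonation of aryl anion 19 by the hydroxyl-derived HF before the ring closes; base-induced γ-deprotonation of 17, with loss of the C2 configuration or shift of the double bond; arylation of nitronate 20 by further aryne. The fallback uses known chemistry in two stages, sets out from 17 and 6 and comes back at 20. The aryne is generated with CsF in MeCN, conditions under which alcohols are O-arylated with protonation of the aryl anion, to give the open aryl ether (1R,2E)-3-[2,4-bis(benzyloxy)phenyl]-1-[4-(benzyloxy)phenyl]-1-[3,5-bis(benzyloxy)phenoxy]-3-nitroprop-2-ene F1. Both ortho positions of its 3,5-bis(benzyloxy)phenoxy ring are equivalent and strongly nucleophilic. An intramolecular Friedel–Crafts-type conjugate addition onto the nitroalkene (diaryl thiourea hydrogen-bond catalysis or Zn(OTf)2, CH2Cl2) then forms the same C3a–C3 bond and gives the nitro compound (2R,3S)-trans-4,6-bis(benzyloxy)-3-{[2,4-bis(benzyloxy)phenyl]nitromethyl}-2-[4-(benzyloxy)phenyl]-2,3-dihydro-1-benzofuran F2. Cs2CO3 in THF converts it into 20.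

2. Step 13. What may go wrong: acylation at C5 between the two benzyloxy groups in place of C7, or acid-induced opening of the C2–O1 bond. The fallback sets out from 21 and comes back at 24. NBS (1 equiv, CH2Cl2, 0 °C) is expected to brominate ring A at C5, the position the acylation would then have preferred, to give the 5-bromo ketone {(2R,3R)-4,6-bis(benzyloxy)-2-[4-(benzyloxy)phenyl]-5-bromo-2,3-dihydro-1-benzofuran-3-yl}[2,4-bis(benzyloxy)phenyl]methanone F3. Acylation with 22 and TFAA can then occur only at C7 and gives the 5-bromo-7-acyl compound 1-{(2R,3R)-4,6-bis(benzyloxy)-3-[2,4-bis(benzyloxy)benzoyl]-2-[4-(benzyloxy)phenyl]-5-bromo-2,3-dihydro-1-benzofuran-7-yl}-2-[4-(benzyloxy)phenyl]ethan-1-one F4. Radical debromination with Bu3SnH and AIBN in toluene at 80 °C then gives 24.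

3. Step 16. What may go wrong: over-oxidation of the electron-rich phenol rings or their sulfenylation by the sulfenic acid, or conjugate addition of the C6 hydroxyl to the new enone with closure of an isoflavanone-type ring. The fallback sets out from 24 and comes back at 29. Step 14 is stopped before the thiol is added and enone 25 is isolated. It is then debenzylated directly with BCl3 and pentamethylbenzene in CH2Cl2 at −78 °C and worked up at pH 5, so that no oxidant meets the free phenols.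

**Further compounds**
F1 | step 11 | (1R,2E)-3-[2,4-bis(benzyloxy)phenyl]-1-[4-(benzyloxy)phenyl]-1-[3,5-bis(benzyloxy)phenoxy]-3-nitroprop-2-ene | c1(OCc2ccccc2)cc(OCc2ccccc2)cc(c1)O[C@@H](c1ccc(OCc2ccccc2)cc1)/C=C(/[N+](=O)[O-])c1ccc(OCc2ccccc2)cc1OCc1ccccc1
F2 | step 11 | (2R,3S)-trans-4,6-bis(benzyloxy)-3-{[2,4-bis(benzyloxy)phenyl]nitromethyl}-2-[4-(benzyloxy)phenyl]-2,3-dihydro-1-benzofuran (epimers at the nitro-bearing carbon) | c1ccccc1COc1cc(OCc3ccccc3)c2c(c1)O[C@@H](c1ccc(OCc3ccccc3)cc1)[C@@H]2C([N+](=O)[O-])c1ccc(OCc3ccccc3)cc1OCc1ccccc1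
F3 | step 13 | {(2R,3R)-4,6-bis(benzyloxy)-2-[4-(benzyloxy)phenyl]-5-bromo-2,3-dihydro-1-benzofuran-3-yl}[2,4-bis(benzyloxy)phenyl]methanone | c1ccccc1COc1c(Br)c(OCc3ccccc3)c2c(c1)O[C@@H](c1ccc(OCc3ccccc3)cc1)[C@@H]2C(=O)c1ccc(OCc3ccccc3)cc1OCc1ccccc1
F4 | step 13 | 1-{(2R,3R)-4,6-bis(benzyloxy)-3-[2,4-bis(benzyloxy)benzoyl]-2-[4-(benzyloxy)phenyl]-5-bromo-2,3-dihydro-1-benzofuran-7-yl}-2-[4-(benzyloxy)phenyl]ethan-1-one | O=C(Cc1ccc(OCc2ccccc2)cc1)c1c(OCc2ccccc2)c(Br)c(OCc2ccccc2)c2c1O[C@@H](c1ccc(OCc3ccccc3)cc1)[C@@H]2C(=O)c1ccc(OCc3ccccc3)cc1OCc1ccccc1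
F0 | step 16 | none | none
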